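**Retrosynthetic overview**
1. Endgame: phenol release, C1 acetylation, and hydride delivery from the ring periphery to a macrocyclic (2Z,6E)-1-oxohumuladienyl vanillate, which sets 1R.
2. Key disconnection C1–C11. The eleven-membered ring is the only carbocycle. It is closed from an acyclic (2Z,6E)-4-aroyloxyfarnesal by H-atom transfer to C10, chromium capture at C11 and addition to the C1 aldehyde. This gives the same bond, the same new C10–H and the same C1–O as farnesyl 1,11-closure, 1,3-hydride shift and water capture.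
3. The Z-enal comes from (S)-5-geranyl-4-methylbutenolide. The lactone locks 2Z; Weinreb opening, aroylation and amide-to-aldehyde reduction follow.
4. The butenolide comes from (E)-geranylacetone, which supplies C3–C11 with its methyl groups (13 carbons) and the 6E olefin. D-Proline α-aminoxylation sets C4, and the Bestmann ylide brings C1–C2.
5. Ring order: transient butenolide (made, then opened), then the cycloundecadiene.

**Assumption:** biogenetic humulane numbering is used: C1 = CH(OAc), C2=C3(CH3), C4 = CH(O-vanilloyl), C5, C6=C7(CH3), C8–C10, C11 = C(CH3)2. In this numbering the target is (1R,2Z,4S,6E). Geranylacetone is bought as the pure E isomer.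

**Step 1**
Reactants: 1 (E)-geranylacetone
Product: 3 (3S,5E)-3-hydroxy-6,10-dimethylundeca-5,9-dien-2-one, via aminoxy ketone 2 (not isolated)
Conditions: 1 (3 equiv, excess recovered), PhNO (1 equiv, syringe pump), D-proline (20 mol %), DMSO, rt; then CuSO4·5H2O (30 mol %), MeOH, 0 °C
Reagents that add atoms: nitrosobenzene O=Nc1ccccc1
Why: Proline-catalysed α-aminoxylation (O-selective nitroso aldol): a methyl alkyl ketone reacts through its more substituted E-enamine, so oxygen enters only at the CH2 that becomes C4, the carboxylic acid of D-proline steers PhN=O to the enamine face that gives 4S (L-proline gives R in this reaction class), and the copper-catalysed N–O cleavage does not touch the stereocentre.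

**Step 2**
Reactants: 3 (3S,5E)-3-hydroxy-6,10-dimethylundeca-5,9-dien-2-one; 4 (triphenylphosphoranylidene)ketene (Bestmann ylide)
Product: 6 (5S)-5-[(2E)-3,7-dimethylocta-2,6-dien-1-yl]-4-methylfuran-2(5H)-one, via acyl ylide 5 (not isolated)
Conditions: 4 (1.2 equiv), toluene, 90 °C
Reagents that add atoms: none
Why: Bestmann butenolide synthesis: the hydroxyl adds to the ketene C=C of 4 to give acyl ylide 5, whose intramolecular Wittig reaction with the methyl ketone closes the lactone, so C1 and C4 are forced cis on the new C2=C3 bond (the 2Z geometry of the target) under neutral conditions that leave C4 untouched.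

**Step 3**
Reactants: 7 vanillic acid
Product: 8 4-acetoxy-3-methoxybenzoic acid
Conditions: Ac2O, pyridine, rt; aqueous work-up
Reagents that add atoms: acetic anhydride CC(=O)OC(C)=O
Why: Phenol acetylation; the aryl acetate masks the phenol against acylation, the chromium step and the periodinane, and it can later be removed in the presence of alkyl esters.

**Step 4**
Reactants: 6 (5S)-5-geranyl-4-methylfuran-2(5H)-one; 8 4-acetoxy-3-methoxybenzoic acid
Product: 11 (2Z,4S,6E)-1-[methoxy(methyl)amino]-3,7,11-trimethyl-1-oxododeca-2,6,10-trien-4-yl 4-acetoxy-3-methoxybenzoate, via acid chloride 9 (not isolated), via hydroxy amide 10 (not isolated)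
Conditions: (a) 8, (COCl)2, cat. DMF, CH2Cl2, concentrate; (b) 6, MeNH(OMe)·HCl/Me3Al (3 equiv each), CH2Cl2, 0 °C, aq. potassium sodium tartrate, cold; (c) crude 10, 9, Et3N, DMAP, CH2Cl2, −20 to 0 °C
Reagents that add atoms: N,O-dimethylhydroxylamine hydrochloride CNOC.Cl; oxalyl chloride O=C(Cl)C(=O)Cl (chlorine of 9 only)
Why: Weinreb aminolysis of the lactone by the weakly basic aluminium amide opens the ring without deprotonating C4–H and keeps the Z-olefin, and immediate DMAP-catalysed O-acylation by 9 (only the O–H bond reacts, so C4 is retained) stops relactonisation and installs the vanillate skeleton.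

**Step 5**
Reactants: 11 aroyloxy Weinreb amide
Product: 12 (2Z,4S,6E)-3,7,11-trimethyl-1-oxododeca-2,6,10-trien-4-yl 4-acetoxy-3-methoxybenzoate
Conditions: Cp2Zr(H)Cl (1.6 equiv), THF, rt, 20 min; silica filtration
Reagents that add atoms: none
Why: Chemoselective amide-to-aldehyde reduction by hydrozirconation of the amide carbonyl: Cp2Zr(H)Cl converts Weinreb amides within minutes into a stable zirconated hemiaminal that gives the aldehyde on work-up, while esters and trisubstituted olefins react far more slowly, so the Z-enal forms without acid or base.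

**Step 6**
Reactants: 12 (2Z,4S,6E)-4-aroyloxyfarnesal
Product: 15 (1S,2Z,4S,6E)-1-hydroxy-3,7,11,11-tetramethylcycloundeca-2,6-dien-4-yl 4-acetoxy-3-methoxybenzoate, via alkylchromium dichloride 13 (not isolated), via chromium alkoxide 14 (not isolated)
Conditions: Fe(dpm)3 (1.5 equiv; dpm = 2,2,6,6-tetramethylheptane-3,5-dionate), CrCl2 (15 equiv, 0.08 M), THF–DMF 4:1, 30 °C; 12 and Ph(i-PrO)SiH2 (3 equiv) added together over 12 h (final 5 mM); pH 4 citrate buffer
Reagents that add atoms: none
Why: Proposed new method: an iron hydride made from Fe(dpm)3 and the silane transfers H• to C10 of the most exposed, terminal trisubstituted olefin (Markovnikov hydrogen atom transfer), the tertiary C11 radical is trapped by the large excess of divalent chromium (about 10^7–10^8 M^-1 s^-1 × 0.08 M, faster than its 6-endo attack on C6=C7 at about 10^3–10^4 s^-1) to give 13, which adds 1,2 to the enal in a Nozaki–Hiyama–Kishi-type step to give 14, so that the C1–C11 bond, the new C10–H and the C1–O reproduce the outcome of 1,11-closure, 1,3-hydride shift and water capture; allylic 1,3-strain (C4–H in the enal plane, tether on the face opposite the aroyloxy group, chromium outside the forming ring) predicts the 1S alcohol, which does not matter because step 7 erases C1; the closest known reaction types are the intermolecular branch-selective olefin–aldehyde coupling by cobalt-salen hydrogen atom transfer with chromium salts, and Nozaki–Hiyama–Kishi macrocyclisation.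

**Step 7**
Reactants: 15 macrocyclic 1S alcohol (with any 1R epimer)
Product: 16 (2Z,4S,6E)-3,7,11,11-tetramethyl-1-oxocycloundeca-2,6-dien-4-yl 4-acetoxy-3-methoxybenzoate
Conditions: Dess–Martin periodinane, NaHCO3, CH2Cl2, 0 °C to rt
Reagents that add atoms: none
Why: Dess–Martin oxidation of the hindered allylic alcohol under buffered neutral conditions gives the Z-enone, merges both C1 epimers, and leaves the esters, both olefin geometries and C4 untouched.

**Step 8**
Reactants: 16 macrocyclic Z-enone
Product: 17 (1R,2Z,4S,6E)-1-hydroxy-3,7,11,11-tetramethylcycloundeca-2,6-dien-4-yl 4-acetoxy-3-methoxybenzoate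
Conditions: NaBH4, CeCl3·7H2O (1.5 equiv each), MeOH–THF, −78 to −40 °C
Reagents that add atoms: none
Why: Luche 1,2-reduction under macrocyclic stereocontrol: allylic 1,3-strain keeps C4–H in the olefin plane and both ring bonds (C4–C5 and C1–C11) on the face opposite the aroyloxy group, the carbonyl is twisted out of conjugation by the quaternary C11, and hydride can reach it only from the ring periphery, which sets 1R.

**Step 9**
Reactants: 17 macrocyclic 1R alcohol
Product: 18 (1R,2Z,4S,6E)-1-acetoxy-3,7,11,11-tetramethylcycloundeca-2,6-dien-4-yl 4-acetoxy-3-methoxybenzoate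
Conditions: Ac2O, Et3N, DMAP, CH2Cl2, rt to 35 °C
Reagents that add atoms: acetic anhydride CC(=O)OC(C)=O
Why: DMAP-catalysed acetylation of the neopentylic C1–OH proceeds at oxygen with retention, and any phenol freed in step 8 is re-acetylated at the same time.

**Step 10**
Reactants: 18 diacetate
Product: 19 CNP0124394.1, (1R,2Z,4S,6E)-1-acetoxy-3,7,11,11-tetramethylcycloundeca-2,6-dien-4-yl 4-hydroxy-3-methoxybenzoate
Conditions: pyrrolidine (1.5 equiv), CH2Cl2, 0 °C, 30 min
Reagents that add atoms: none
Why: Chemoselective aminolysis: the aryl acetate is an activated ester with a phenoxide leaving group and is cleaved within minutes, whereas the hindered C1 acetate and the C4 aroate are inert.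

**Compound list**
1 | (E)-geranylacetone | CC(=O)CC/C=C(\C)CCC=C(C)C | starting material
2 | (3S,5E)-6,10-dimethyl-3-[(phenylamino)oxy]undeca-5,9-dien-2-one | CC(=O)[C@@H](ONc1ccccc1)C/C=C(\C)CCC=C(C)C | intermediate
3 | (3S,5E)-3-hydroxy-6,10-dimethylundeca-5,9-dien-2-one | CC(=O)[C@@H](O)C/C=C(\C)CCC=C(C)C | intermediate
4 | (triphenylphosphoranylidene)ketene | O=C=C=P(c1ccccc1)(c1ccccc1)c1ccccc1 | starting material
5 | (triphenylphosphoranylidene)acetate ester of 3 | CC(=O)[C@@H](OC(=O)C=P(c1ccccc1)(c1ccccc1)c1ccccc1)C/C=C(\C)CCC=C(C)C | intermediate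
6 | (5S)-5-geranyl-4-methylfuran-2(5H)-one | O=C1C=C(C)[C@H](C/C=C(\C)CCC=C(C)C)O1 | intermediate
7 | vanillic acid | COc1cc(C(=O)O)ccc1O | starting material
8 | 4-acetoxy-3-methoxybenzoic acid | CC(=O)Oc1ccc(cc1OC)C(=O)O | intermediate
9 | 4-acetoxy-3-methoxybenzoyl chloride | CC(=O)Oc1ccc(cc1OC)C(=O)Cl | intermediate
10 | (2Z,4S,6E)-4-hydroxy-N-methoxy-N,3,7,11-tetramethyldodeca-2,6,10-trienamide | CON(C)C(=O)/C=C(/C)[C@@H](O)C/C=C(\C)CCC=C(C)C | intermediate
11 | 4-O-(4-acetoxy-3-methoxybenzoyl) derivative of 10 | CON(C)C(=O)/C=C(/C)[C@@H](OC(=O)c1ccc(OC(C)=O)c(OC)c1)C/C=C(\C)CCC=C(C)C | intermediate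
12 | (2Z,4S,6E)-4-(4-acetoxy-3-methoxybenzoyloxy)farnesal | O=C/C=C(/C)[C@@H](OC(=O)c1ccc(OC(C)=O)c(OC)c1)C/C=C(\C)CCC=C(C)C | intermediate
13 | C11 tertiary alkylchromium dichloride of 10,11-dihydro-12 | O=C/C=C(/C)[C@@H](OC(=O)c1ccc(OC(C)=O)c(OC)c1)C/C=C(\C)CCCC(C)(C)[Cr](Cl)Cl | intermediate
14 | dichlorochromium alkoxide of 15 | CC(=O)Oc1ccc(cc1OC)C(=O)O[C@H]2C/C=C(\C)CCCC(C)(C)[C@@H](O[Cr](Cl)Cl)/C=C\2C | intermediate
15 | (1S,2Z,4S,6E)-1-hydroxyhumula-2,6-dien-4-yl 4-acetoxy-3-methoxybenzoate | CC(=O)Oc1ccc(cc1OC)C(=O)O[C@H]2C/C=C(\C)CCCC(C)(C)[C@@H](O)/C=C\2C | intermediate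
16 | (2Z,4S,6E)-1-oxohumula-2,6-dien-4-yl 4-acetoxy-3-methoxybenzoate | CC(=O)Oc1ccc(cc1OC)C(=O)O[C@H]2C/C=C(\C)CCCC(C)(C)C(=O)/C=C\2C | intermediate
17 | (1R,2Z,4S,6E)-1-hydroxyhumula-2,6-dien-4-yl 4-acetoxy-3-methoxybenzoate | CC(=O)Oc1ccc(cc1OC)C(=O)O[C@H]2C/C=C(\C)CCCC(C)(C)[C@H](O)/C=C\2C | intermediate
18 | (1R,2Z,4S,6E)-1-acetoxyhumula-2,6-dien-4-yl 4-acetoxy-3-methoxybenzoate | CC(=O)Oc1ccc(cc1OC)C(=O)O[C@H]2C/C=C(\C)CCCC(C)(C)[C@H](OC(C)=O)/C=C\2C | intermediate
19 | CNP0124394.1 | COc1cc(C(=O)O[C@H]2C/C=C(\C)CCCC(C)(C)[C@H](OC(C)=O)/C=C\2C)ccc1O | target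

**Total step count:** 10.
**Longest linear sequence:** 9 (steps 1, 2, 4–10).

**Steps most likely to fail**

**Step 6 (ring closure).**
- H• may also go to C6=C7. That would give a seven-membered carbinol, a 5-exo addition to the enal, or E/Z scrambling.
- The weak tertiary C–Cr bond can re-open and leak into 6-endo cyclisation.
- Simple hydrogenation of the terminal olefin also competes.
- A yield above about 30 % is not expected.

The fallback replaces the open-shell C11 species with a closed-shell allylchromium. It sets out from 12 and comes back at 15. Oxyselenation of the terminal olefin with N-(phenylseleno)phthalimide and water (Markovnikov, terminal-selective like polyprenoid bromohydrin formation) gives the hydroxy selenide F1. H2O2 gives the selenoxide F2, whose syn-elimination away from the carbinol gives the (9E) tertiary allylic alcohol F3. SOCl2 (SNi′) gives the secondary allylic chloride F4. CrCl2 in THF–DMF at high dilution gives the allylchromium dichloride F5. This species ignores C6=C7 and attacks the aldehyde through its γ-carbon C11 (Nozaki–Hiyama allylation) to give the humula-2,6,9-trienol F6. Diimide (2-nitrobenzenesulfonyl hydrazide, Et3N) saturates only the disubstituted C9=C10 bond and delivers 15. Either C1 epimer serves, because step 7 follows.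

**Step 8 (facial selectivity at C1).** The conformational model may be wrong, and the ring could return the 1S alcohol. The fallback hands stereocontrol from the ring to a chiral reagent. It sets out from 16 and comes back at 17. It uses (S)-2-methyl-CBS-oxazaborolidine with catecholborane in toluene at −78 °C. The quaternary C11 side acts as the large group, which corresponds to the 1R alcohol. No new compound is made.

**Step 4 (lactone opening and aroylation).** Hydroxy amide 10 may relactonise faster than it is acylated, or the amine may add in conjugate fashion. The fallback avoids any acyl group at C1 while C4–OH is free. It sets out from 6 and comes back at 12, so step 5 is skipped as well. Exhaustive reduction with i-Bu2AlH gives the (2Z,4S,6E)-farnesa-2,6,10-triene-1,4-diol F7. TBSCl and imidazole at −20 °C silylate only the primary hydroxyl and give the mono-TBS ether F8. Acylation with 9, Et3N and DMAP gives the aroate F9. HF·pyridine frees the primary allylic alcohol F10, and MnO2 oxidises it to 12.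

**Further compounds**
F1 | step 6 | hydroxy selenide (C10–SePh, C11–OH) of 12 | O=C/C=C(/C)[C@@H](OC(=O)c1ccc(OC(C)=O)c(OC)c1)C/C=C(\C)CCC([Se]c1ccccc1)C(C)(C)O
F2 | step 6 | selenoxide of F1 | O=C/C=C(/C)[C@@H](OC(=O)c1ccc(OC(C)=O)c(OC)c1)C/C=C(\C)CCC([Se](=O)c1ccccc1)C(C)(C)O
F3 | step 6 | (2Z,4S,6E,9E)-11-hydroxy tertiary allylic alcohol enal | O=C/C=C(/C)[C@@H](OC(=O)c1ccc(OC(C)=O)c(OC)c1)C/C=C(\C)C/C=C/C(C)(C)O
F4 | step 6 | C9 secondary allylic chloride enal | O=C/C=C(/C)[C@@H](OC(=O)c1ccc(OC(C)=O)c(OC)c1)C/C=C(\C)CC(Cl)C=C(C)C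
F5 | step 6 | C9 allylchromium dichloride | O=C/C=C(/C)[C@@H](OC(=O)c1ccc(OC(C)=O)c(OC)c1)C/C=C(\C)CC([Cr](Cl)Cl)C=C(C)C
F6 | step 6 | (1S,2Z,4S,6E,9E)-1-hydroxyhumula-2,6,9-trien-4-yl 4-acetoxy-3-methoxybenzoate | CC(=O)Oc1ccc(cc1OC)C(=O)O[C@H]2C/C=C(\C)C/C=C/C(C)(C)[C@@H](O)/C=C\2C
F0 | step 8 | none | none
F7 | step 4 | (2Z,4S,6E)-3,7,11-trimethyldodeca-2,6,10-triene-1,4-diol | OC/C=C(/C)[C@@H](O)C/C=C(\C)CCC=C(C)C
F8 | step 4 | 1-O-TBS ether of F7 | CC(C)(C)[Si](C)(C)OC/C=C(/C)[C@@H](O)C/C=C(\C)CCC=C(C)C
F9 | step 4 | 4-O-(4-acetoxy-3-methoxybenzoyl) derivative of F8 | CC(C)(C)[Si](C)(C)OC/C=C(/C)[C@@H](OC(=O)c1ccc(OC(C)=O)c(OC)c1)C/C=C(\C)CCC=C(C)C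
F10 | step 4 | (2Z,4S,6E)-1-hydroxy-3,7,11-trimethyldodeca-2,6,10-trien-4-yl 4-acetoxy-3-methoxybenzoate | OC/C=C(/C)[C@@H](OC(=O)c1ccc(OC(C)=O)c(OC)c1)C/C=C(\C)CCC=C(C)C
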